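## Retrosynthetic overview

1. The target is numbered as a cyclodeca-1,3-diene: C1 carries the diene CO2H, C6 is the quaternary carbon, C7 carries the second CO2H, C10 the methylidene. It comes from saponification of a bicyclic precursor in which the C7 acid and the furyl ketone are masked together as one enol δ-lactone and the C1 acid is a methyl ester.
2. The ten-membered ring is closed by ring-closing metathesis at C3=C4 (allyl on C6 plus the vinyl end of the dienoate); the ring size enforces the Z alkene.
3. The cross-conjugated triene ester is made by Stille coupling (C10–C1 bond) of a 2-stannyl-1-alkene with methyl (Z)-2-bromopenta-2,4-dienoate.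
4. C6 and C7 are set together by one NHC-catalysed azolium-enolate [4+2] between a racemic α-chloroaldehyde and a (Z)-β,β-disubstituted 3-furyl enone; all inputs are achiral or racemic with the stereocentre erased.
5. Ring order: six-membered enol lactone first, ten-membered carbocycle second, lactone opened last.

Assumption: catalyst-bound species of catalytic cycles (azolium enolate, organopalladium and ruthenium-carbene species) are described in words and not numbered.

## Route

Step 1
Reactants: 1 hex-5-yn-1-ol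
Product: 2 5-bromohex-5-en-1-ol
Conditions: Et4NBr, HBr, CH2Cl2, 40 °C
Reagents that add atoms: hydrogen bromide, Br
Why: Markovnikov hydrobromination of the terminal alkyne by Et4N+ HBr2− stops at the 2-bromo-1-alkene; no stereocentre is formed.

Step 2
Reactants: 2 5-bromohex-5-en-1-ol
Product: 4 5-bromo-2-chlorohex-5-enal (racemic), via 5-bromohex-5-enal 3 (not isolated)
Conditions: TCCA, TEMPO (2 mol%), CH2Cl2, 0 → 23 °C; filtered and used crude
Reagents that add atoms: trichloroisocyanuric acid, O=C1N(Cl)C(=O)N(Cl)C(=O)N1Cl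
Why: TEMPO/N-chloroamide oxidation of the primary alcohol followed by in situ α-chlorination of the aldehyde by the same reagent (one-pot alcohol to α-chloroaldehyde); the labile C2 centre is racemic and is erased in step 6.

Step 3
Reactants: 5 furan-3-carbonyl chloride; 6 propyne
Product: 7 1-(furan-3-yl)but-2-yn-1-one
Conditions: PdCl2(PPh3)2 (2 mol%), CuI (4 mol%), Et3N, THF, 23 °C
Reagents that add atoms: none
Why: acyl Sonogashira coupling of an aroyl chloride with a terminal alkyne gives the ynone directly.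

Step 4
Reactants: 7 1-(furan-3-yl)but-2-yn-1-one
Product: 8 (2Z)-1-(furan-3-yl)-3-iodobut-2-en-1-one
Conditions: NaI, AcOH, 23 °C, dark
Reagents that add atoms: sodium iodide, [Na+].[I-]
Why: conjugate hydroiodination of the ynone (anti addition of HI under kinetic control) puts iodine cis to the acyl group.

Step 5
Reactants: 8 (2Z)-1-(furan-3-yl)-3-iodobut-2-en-1-one; 9 allyltributylstannane
Product: 10 (2Z)-1-(furan-3-yl)-3-methylhexa-2,5-dien-1-one
Conditions: Pd2(dba)3 (2.5 mol%), AsPh3 (10 mol%), DMF, 23 °C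
Reagents that add atoms: none
Why: Stille coupling of the β-iodoenone with retention of alkene geometry leaves allyl cis and methyl trans to the acyl group, the geometry that defines the C6/C7 relationship in step 6.

Step 6
Reactants: 4 5-bromo-2-chlorohex-5-enal; 10 (2Z)-1-(furan-3-yl)-3-methylhexa-2,5-dien-1-one
Product: 11 (3R,4S)-3-(3-bromobut-3-en-1-yl)-6-(furan-3-yl)-4-methyl-4-(prop-2-en-1-yl)-3,4-dihydro-2H-pyran-2-one
Conditions: aminoindanol-derived N-mesityl triazolium chloride [(5aS,10bR), 20 mol%], Et3N (1.5 equiv), EtOAc, 23 → 40 °C, slow addition of 4 (1.5 equiv)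
Reagents that add atoms: none
Why: Proposed new method: NHC-catalysed azolium-enolate oxodiene [4+2] (Michael addition–lactonisation) extended to an acyclic β,β-dialkyl enone so that an all-carbon quaternary centre forms next to the enolate carbon; the carbene adds to racemic 4 and chloride loss gives a single (Z)-azolium enolate, which adds through the endo transition state to the enone (held s-cis by A1,3 strain), the catalyst's indane wall selecting the enolate face (3R) and the endo geometry placing the side chain cis to the β-substituent trans to the acyl group (methyl) and trans to allyl (4S), after which irreversible O-acylation closes the lactone and frees the carbene; the closest known reaction is the NHC-catalysed hetero-Diels–Alder of α-chloroaldehydes or enals with β-monosubstituted enones giving cis-3,4-disubstituted dihydropyranones.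

Step 7
Reactants: 11 (3R,4S)-3-(3-bromobut-3-en-1-yl)-6-(furan-3-yl)-4-methyl-4-(prop-2-en-1-yl)-3,4-dihydro-2H-pyran-2-one
Product: 12 (3R,4S)-6-(furan-3-yl)-4-methyl-4-(prop-2-en-1-yl)-3-[3-(trimethylstannyl)but-3-en-1-yl]-3,4-dihydro-2H-pyran-2-one
Conditions: Me3SnSnMe3 (1.5 equiv), Pd(PPh3)4 (5 mol%), toluene, 90 °C
Reagents that add atoms: hexamethylditin, C[Sn](C)(C)[Sn](C)(C)C
Why: Pd-catalysed stannylation of the vinyl bromide under neutral conditions that leave the enol lactone, allyl group and both stereocentres untouched.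

Step 8
Reactants: 13 acrolein; 14 methyl (triphenyl-λ5-phosphanylidene)acetate
Product: 16 methyl (2Z)-2-bromopenta-2,4-dienoate, via methyl bromo(triphenylphosphoranylidene)acetate 15 (not isolated)
Conditions: NBS, CH2Cl2, −20 °C; then 13, −20 → 23 °C; used as a cold solution
Reagents that add atoms: N-bromosuccinimide, O=C1CCC(=O)N1Br
Why: α-bromination of the stabilised ylide followed by Wittig olefination of acrolein, which places the vinyl group trans to the ester and therefore cis to bromine (2Z).

Step 9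
Reactants: 12 (3R,4S)-6-(furan-3-yl)-4-methyl-4-(prop-2-en-1-yl)-3-[3-(trimethylstannyl)but-3-en-1-yl]-3,4-dihydro-2H-pyran-2-one; 16 methyl (2Z)-2-bromopenta-2,4-dienoate
Product: 17 methyl (2E)-2-{4-[(3R,4S)-6-(furan-3-yl)-4-methyl-2-oxo-4-(prop-2-en-1-yl)-3,4-dihydro-2H-pyran-3-yl]but-1-en-2-yl}penta-2,4-dienoate
Conditions: Pd2(dba)3 (5 mol%), AsPh3 (20 mol%), CuI (20 mol%), NMP, 23 → 40 °C, dark
Reagents that add atoms: none
Why: Stille coupling of the reactive α-bromoenoate with the vinylstannane proceeds with retention, so the vinyl group ends cis to the new alkenyl substituent, as ring closure requires.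

Step 10
Reactants: 17 methyl (2E)-2-{4-[(3R,4S)-6-(furan-3-yl)-4-methyl-2-oxo-4-(prop-2-en-1-yl)-3,4-dihydro-2H-pyran-3-yl]but-1-en-2-yl}penta-2,4-dienoate
Product: 18 methyl (4aS,6Z,8E,12aR)-3-(furan-3-yl)-4a-methyl-10-methylidene-1-oxo-4a,5,10,11,12,12a-hexahydro-1H-cyclodeca[c]pyran-9-carboxylate (the target's C1 methyl ester with the C7 carboxyl lactonised onto the enol of the furyl ketone)
Conditions: Grubbs first-generation catalyst (2 × 10 mol%), CH2Cl2 (0.5 mM), 40 °C
Reagents that add atoms: none
Why: ring-closing metathesis in which the allyl group loads the catalyst and closes onto the monosubstituted diene terminus with loss of ethene, the first-generation catalyst being chosen because it is sluggish toward the 1,1-disubstituted and trisubstituted conjugated alkenes; the ten-membered ring allows only the Z C3=C4 bond and no stereocentre is touched.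

Step 11
Reactants: 18 methyl (4aS,6Z,8E,12aR)-3-(furan-3-yl)-4a-methyl-10-methylidene-1-oxo-4a,5,10,11,12,12a-hexahydro-1H-cyclodeca[c]pyran-9-carboxylate
Product: 20 (1E,3Z,6S,7R)-6-[2-(furan-3-yl)-2-oxoethyl]-6-methyl-10-methylidenecyclodeca-1,3-diene-1,7-dicarboxylic acid (target), via C1-methyl ester C7-acid 19 (not isolated)
Conditions: LiOH·H2O (10 equiv), THF/H2O 3:1, 0 → 40 °C; then 1 M HCl to pH 3
Reagents that add atoms: water, O; lithium hydroxide, [Li+].[OH-]
Why: saponification in which hydroxide first opens the activated enol lactone (freeing the C7 carboxylate and the furyl ketone) and then cleaves the hindered dienoate methyl ester; C7 is then α to a carboxylate and C6 is quaternary, so neither can epimerise.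

## Compound list

1 | hex-5-yn-1-ol | C#CCCCCO | starting material
2 | 5-bromohex-5-en-1-ol | C=C(Br)CCCCO | intermediate
3 | 5-bromohex-5-enal | C=C(Br)CCCC=O | intermediate (not isolated)
4 | 5-bromo-2-chlorohex-5-enal (racemic) | C=C(Br)CCC(Cl)C=O | intermediate
5 | furan-3-carbonyl chloride | O=C(Cl)c1ccoc1 | starting material
6 | propyne | CC#C | starting material
7 | 1-(furan-3-yl)but-2-yn-1-one | CC#CC(=O)c1ccoc1 | intermediate
8 | (2Z)-1-(furan-3-yl)-3-iodobut-2-en-1-one | C/C(I)=C/C(=O)c1ccoc1 | intermediate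
9 | allyltributylstannane | C=CC[Sn](CCCC)(CCCC)CCCC | starting material
10 | (2Z)-1-(furan-3-yl)-3-methylhexa-2,5-dien-1-one | C=CC/C(C)=C\C(=O)c1ccoc1 | intermediate
11 | (3R,4S)-3-(3-bromobut-3-en-1-yl)-6-(furan-3-yl)-4-methyl-4-(prop-2-en-1-yl)-3,4-dihydro-2H-pyran-2-one | C=C(Br)CC[C@@H](C(=O)O1)[C@](C)(C=C1c2ccoc2)CC=C | intermediate
12 | (3R,4S)-6-(furan-3-yl)-4-methyl-4-(prop-2-en-1-yl)-3-[3-(trimethylstannyl)but-3-en-1-yl]-3,4-dihydro-2H-pyran-2-one | C=C([Sn](C)(C)C)CC[C@@H](C(=O)O1)[C@](C)(C=C1c2ccoc2)CC=C | intermediate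
13 | acrolein (prop-2-enal) | C=CC=O | starting material
14 | methyl (triphenyl-λ5-phosphanylidene)acetate | COC(=O)C=P(c1ccccc1)(c1ccccc1)c1ccccc1 | starting material
15 | methyl bromo(triphenyl-λ5-phosphanylidene)acetate | COC(=O)C(Br)=P(c1ccccc1)(c1ccccc1)c1ccccc1 | intermediate (not isolated)
16 | methyl (2Z)-2-bromopenta-2,4-dienoate | C=C/C=C(\Br)C(=O)OC | intermediate
17 | methyl (2E)-2-{4-[(3R,4S)-6-(furan-3-yl)-4-methyl-2-oxo-4-(prop-2-en-1-yl)-3,4-dihydro-2H-pyran-3-yl]but-1-en-2-yl}penta-2,4-dienoate | C=C/C=C(C(=O)OC)\C(=C)CC[C@@H](C(=O)O1)[C@](C)(C=C1c2ccoc2)CC=C | intermediate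
18 | methyl (4aS,6Z,8E,12aR)-3-(furan-3-yl)-4a-methyl-10-methylidene-1-oxo-4a,5,10,11,12,12a-hexahydro-1H-cyclodeca[c]pyran-9-carboxylate | C=C1CC[C@@H](C(=O)O2)[C@](C)(C=C2c3ccoc3)C/C=C\C=C/1C(=O)OC | intermediate
19 | 1-methyl hydrogen (1E,3Z,6S,7R)-6-[2-(furan-3-yl)-2-oxoethyl]-6-methyl-10-methylidenecyclodeca-1,3-diene-1,7-dicarboxylate | C=C1CC[C@@H](C(=O)O)[C@](C)(CC(=O)c2ccoc2)C/C=C\C=C/1C(=O)OC | intermediate (not isolated)
20 | (1E,3Z,6S,7R)-6-[2-(furan-3-yl)-2-oxoethyl]-6-methyl-10-methylidenecyclodeca-1,3-diene-1,7-dicarboxylic acid | C=C1CC[C@@H](C(=O)O)[C@](C)(CC(=O)c2ccoc2)C/C=C\C=C/1C(=O)O | target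

## Step count and risks

Total steps: 11. Longest linear sequence: 8 steps (steps 3, 4, 5, 6, 7, 9, 10, 11, from furan-3-carbonyl chloride).

**Step 6 (the proposed new step).** The β,β-dialkyl enone may be too unreactive, or the dr/ee may erode through E/Z isomerisation of 10. The catalyst antipode that gives 3R is assigned by analogy and must be confirmed in a first run. The fallback uses known chemistry, sets out from enone 10 and alcohol 2, and returns at lactone 11.
- CBS reduction of 10 (the Me-CBS antipode that gives the 1R carbinol, catecholborane, toluene, −78 °C) gives (1R,2Z)-1-(furan-3-yl)-3-methylhexa-2,5-dien-1-ol F1.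
- Alcohol 2 is oxidised (TEMPO, PhI(OAc)2, MeCN/H2O) to 5-bromohex-5-enoic acid F2.
- DCC/DMAP joins them as (1R,2Z)-1-(furan-3-yl)-3-methylhexa-2,5-dien-1-yl 5-bromohex-5-enoate F3.
- LDA in THF at −78 °C followed by TMSCl gives the (E)-trimethylsilyl ketene acetal F4, with the side chain cis to the allylic oxygen.
- On warming, F4 undergoes Ireland–Claisen rearrangement through a chair with equatorial furyl, axial Z-allyl and equatorial methyl. This transfers the carbinol chirality and gives the trimethylsilyl ester F5.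
- Work-up hydrolyses F5 to (2R,3S,4E)-2-(3-bromobut-3-en-1-yl)-5-(furan-3-yl)-3-methyl-3-(prop-2-en-1-yl)pent-4-enoic acid F6.
- Phenylselenolactonisation (PhSeCl, CH2Cl2, −78 °C) should attack the furyl-conjugated alkene, the most electron-rich one, 6-endo at the furyl-stabilised carbon. It gives the 5-(phenylselanyl) δ-lactone F7.
- H2O2/pyridine gives the selenoxide F8, whose syn-elimination (only the C6–H is available) delivers 11.

**Step 10 (ring-closing metathesis).** The ruthenium alkylidene on the allyl group can instead close a seven-membered ring onto the 1,1-disubstituted methylidene, and the strained ten-membered ring may give dimers. Triene 17 can also undergo 6π-electrocyclisation if heated. The fallback closes the ring at the C10–C1 bond with palladium instead, after the Z alkene has been set separately. It sets out from stannane 12 and returns at 18.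
- Z-retentive cross-metathesis of 12 with (Z)-but-2-ene-1,4-diol (Ru catechodithiolate catalyst, THF, 22 °C) gives (3R,4S)-6-(furan-3-yl)-4-[(2Z)-4-hydroxybut-2-en-1-yl]-4-methyl-3-[3-(trimethylstannyl)but-3-en-1-yl]-3,4-dihydro-2H-pyran-2-one F9.
- Dess–Martin oxidation (NaHCO3, 0 °C) gives the (2Z)-enal F10, used at once.
- Wittig reaction with ylide 15, made as in step 8, gives the (2Z,4Z)-2-bromodienoate F11.
- Intramolecular Stille coupling (Pd2(dba)3, AsPh3, CuI, NMP, 1 mM, 23 °C) gives 18.

**Step 9 (Stille coupling).** The 1,1-disubstituted stannane may transmetalate slowly, and 16 may polymerise or homocouple. The fallback reverses the roles of the partners. It sets out from bromide 11 (skipping step 7) and bromide 16 and returns at 17.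
- 16 is stannylated (Me3SnSnMe3, Pd(PPh3)4, toluene, 60 °C) to methyl (2Z)-2-(trimethylstannyl)penta-2,4-dienoate F12.
- F12 is coupled with vinyl bromide 11 (Pd(PPh3)4, CuI, CsF, DMF, 40 °C) to give 17.

## Further compounds

F1 | step 6 | (1R,2Z)-1-(furan-3-yl)-3-methylhexa-2,5-dien-1-ol | C=CC/C(C)=C\[C@@H](O)c1ccoc1
F2 | step 6 | 5-bromohex-5-enoic acid | C=C(Br)CCCC(=O)O
F3 | step 6 | (1R,2Z)-1-(furan-3-yl)-3-methylhexa-2,5-dien-1-yl 5-bromohex-5-enoate | C=CC/C(C)=C\[C@@H](OC(=O)CCCC(Br)=C)c1ccoc1
F4 | step 6 | (E)-trimethylsilyl ketene acetal of F3 | C=CC/C(C)=C\[C@@H](O/C(O[Si](C)(C)C)=C\CCC(Br)=C)c1ccoc1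
F5 | step 6 | trimethylsilyl (2R,3S,4E)-2-(3-bromobut-3-en-1-yl)-5-(furan-3-yl)-3-methyl-3-(prop-2-en-1-yl)pent-4-enoate | C=C(Br)CC[C@@H](C(=O)O[Si](C)(C)C)[C@](C)(/C=C/c1ccoc1)CC=C
F6 | step 6 | (2R,3S,4E)-2-(3-bromobut-3-en-1-yl)-5-(furan-3-yl)-3-methyl-3-(prop-2-en-1-yl)pent-4-enoic acid | C=C(Br)CC[C@@H](C(=O)O)[C@](C)(/C=C/c1ccoc1)CC=C
F7 | step 6 | 5-(phenylselanyl)-5,6-dihydro analogue of 11 (tetrahydropyran-2-one; lactone α-carbon and quaternary carbon as in 11, 5,6-trans, mixture at C5/C6) | C=C(Br)CC[C@@H](C(=O)O1)[C@](C)(C([Se]c2ccccc2)C1c3ccoc3)CC=C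
F8 | step 6 | selenoxide of F7 | C=C(Br)CC[C@@H](C(=O)O1)[C@](C)(C([Se](=O)c2ccccc2)C1c3ccoc3)CC=C
F9 | step 10 | (3R,4S)-6-(furan-3-yl)-4-[(2Z)-4-hydroxybut-2-en-1-yl]-4-methyl-3-[3-(trimethylstannyl)but-3-en-1-yl]-3,4-dihydro-2H-pyran-2-one | C=C([Sn](C)(C)C)CC[C@@H](C(=O)O1)[C@](C)(C=C1c2ccoc2)C/C=C\CO
F10 | step 10 | (2Z)-4-{(3R,4S)-6-(furan-3-yl)-4-methyl-2-oxo-3-[3-(trimethylstannyl)but-3-en-1-yl]-3,4-dihydro-2H-pyran-4-yl}but-2-enal | C=C([Sn](C)(C)C)CC[C@@H](C(=O)O1)[C@](C)(C=C1c2ccoc2)C/C=C\C=O
F11 | step 10 | methyl (2Z,4Z)-2-bromo-6-{(3R,4S)-6-(furan-3-yl)-4-methyl-2-oxo-3-[3-(trimethylstannyl)but-3-en-1-yl]-3,4-dihydro-2H-pyran-4-yl}hexa-2,4-dienoate | C=C([Sn](C)(C)C)CC[C@@H](C(=O)O1)[C@](C)(C=C1c2ccoc2)C/C=C\C=C(/Br)C(=O)OC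
F12 | step 9 | methyl (2Z)-2-(trimethylstannyl)penta-2,4-dienoate | C=C/C=C(\[Sn](C)(C)C)C(=O)OC
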